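The earlier runs and the new flask come from a simulation with made-up constants; scatter was added.

The amounts of side product in the earlier runs were what I had, and the recipes and questions stood thus:

| flask | substrate | partner | remark | time |
|---|---|---|---|---|
| dusk | 10 mM | 1.8 equiv | run made earlier |  |
| noon | 14 mM | 1.8 equiv | run made earlier |  |
| spring | 22 mM | 1.8 equiv | run made earlier |  |
| winter | 10 mM | 3.6 equiv | run made earlier |  |
| Thursday's | 10 mM | 1.80 equiv | everything together at the start | 3.0 h |
| Wednesday's | 10 mM | 1.80 equiv (fed, over 2.5 h) | all else is in the flask from the start; the feed brings no volume worth counting | 3.0 h |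
| Sunday's | 10 mM (fed, over 2.5 h) | 1.80 equiv | all else is in the flask from the start; the feed brings no volume worth counting | 3.0 h |
| Friday's | 10 mM | 1.80 equiv (in portions, 2, over 2.5 h) | first portion at the start, last at 2.5 h | 3.0 h |

- dusk (time / min: side product / %, target / %): 25.0: 20.5, 10.6; 50.0: 35.6, 10.8; 80.0: 50.3, 7.6; 120: 63.7, 7.5
- noon (time / h: side product / %, target / %): 0.417: 26.9, 9.1; 1.00: 44.8, 8.3; 2.00: 65.9, 5.6; 3.00: 80.1, 3.9
- spring (time / h: side product / %, target / %): 0.417: 28.7, 12.3; 1.00: 49.2, 10.1; 2.00: 69.6, 3.9; 3.00: 85.2, 2.1
- winter (time / h: side product / %, target / %): 0.417: 30.1, 10.5; 1.00: 52.7, 11.1; 2.00: 74.1, 5.5; 3.00: 85.7, 2.1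

(scatter of a reading: 1 percentage point)



* the flask that comes out highest in amount of side product, in percent of the substrate charged, or "all alike" when all lie within 1.5 percentage points (Thursday's / Wednesday's / Sunday's / Friday's / all alike)
* side product at the end, in percent of the substrate charged, Thursday's
* side product at the end, in percent of the substrate charged, Wednesday's
* side product at the end, in percent of the substrate charged, Sunday's
* side product at the end, in percent of the substrate charged, Friday's

From the last dusk reading I read 0.507 /h as the clock constant, the natural logarithm of the reciprocal of the share of substrate not yet side product, divided by the time, an apparent constant averaged over the 120 min of that reading.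

Which concentration set it? The spring run, at 2.20 times the dusk substrate and 39.6 mM of partner, read 0.637 /h, while the winter run, on the dusk substrate with 36.0 mM of partner, read 0.648 /h, about the same. So I took partner as the concentration that moved the clock, and weakly, since twice the partner raised it by a factor of just 1.28.

What did that give? Thursday's flask repeated dusk, so I reckoned 78.1%. In Sunday's flask each slice of fed substrate aged on its own for the time left to it, and averaging those slices at 0.507 /h gave 56.0%. Friday's flask had been given half the partner until 2.5 h, and Wednesday's flask was still filling until then, so I expected both clocks to run slower than 0.507 /h and both flasks to end below Thursday's, though I put no number on them. Thursday's flask was my pick.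

The forecast also named Thursday's, at 79%, with 60% for Wednesday's, 60% for Friday's and 59% for Sunday's, a little above my figure, on the grounds that “late-fed substrate has little time to react”.

Thursday's came out highest, at 75.8%, 15 percentage points above Wednesday's 60.8%, with Friday's at 60.1% and Sunday's at 56.7%. The equations behind the flasks were these:

    substrate + partner ⇌ adduct, settled at all times (K = 60.7 /M)
    adduct ⇌ target (K = 0.440, k = 0.0301 /min)
    target ⇌ isomer of the product (K = 0.558, k = 0.120 /min)
    adduct → side product (k = 0.0259 /min)

Thursday's end value reads back as a clock constant of 0.472 /h, a little lower than the 0.507 /h of dusk, and 51% of Thursday's partner was left at the end. Put through the same slices, that Thursday constant gives 53.7% for Sunday's flask, which stood higher at 56.7%, and at 1.50 h Sunday's flask held 76.2% of its partner against 56.6% in Thursday's.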